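**Retrosynthetic overview**

- Robustol ⇐ global O‑demethylation and alkene hydrogenation of a 22‑membered cycloalkene that carries a C7=C8 double bond in the middle of the C14 bridge (bridge numbered C1–C14 from ring B, the 2,6‑dioxygenated aryl ring, to ring A, the 3‑hydroxyphenoxy ring).
- Cycloalkene ⇐ intramolecular McMurry reductive coupling of an acyclic diaryl ether dialdehyde: C7 and C8 are both aldehyde carbons, two carbons of like polarity united through titanium ketyl radicals.
- Enabling feature: the C7–C8 bond bisects the tetradecamethylene bridge. C7 lies seven carbons from C4 of ring B and C8 seven carbons from C5 of ring A, so the two halves are identical seven‑carbon arms with interchangeable termini, and the strain‑free 22‑membered ring hinged at the diaryl ether oxygen has no stereocentre.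
- Dialdehyde ⇐ two‑directional arm growth (double Wittig with a C6 hydroxy‑ylide, hydrogenation, oxidation) on a diaryl ether bis‑benzaldehyde ⇐ Ullmann coupling of syringaldehyde with 3‑bromo‑5‑methoxybenzaldehyde.
- Ring order: rings A and B are bought as arenes; the only ring formed is the 22‑membered macrocycle (ring C), in the key step.

Key step: step 6

Remark on the chemistry: robustol has no stereocentre; the alkene geometries that arise on the way are erased by hydrogenation, so geometric mixtures are carried forward, and the four starting materials are taken as commercial.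

**Route**

Step 1
Reactants: 1 syringaldehyde (4‑hydroxy‑3,5‑dimethoxybenzaldehyde); 2 3‑bromo‑5‑methoxybenzaldehyde
Product: 3 4‑(3‑formyl‑5‑methoxyphenoxy)‑3,5‑dimethoxybenzaldehyde
Conditions: CuI (cat.), picolinic acid (cat.), K3PO4, DMSO, 90 °C, Ar
Reagents that add atoms: none
Why: Ullmann‑type copper‑catalysed diaryl ether synthesis, in which the N,O‑chelating picolinate ligand should keep monovalent copper active toward the doubly ortho‑substituted phenoxide, the aryl bromide is activated by its formyl group, and neither non‑enolisable aldehyde is affected by K3PO4.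

Step 2
Reactants: 4 6‑bromohexan‑1‑ol; 5 triphenylphosphine
Product: 6 (6‑hydroxyhexyl)triphenylphosphonium bromide
Conditions: MeCN, reflux; trituration with Et2O
Reagents that add atoms: none
Why: SN2 quaternisation of triphenylphosphine by the primary bromide (phosphonium salt formation), which the free hydroxyl group does not disturb.

Step 3
Reactants: 3 4‑(3‑formyl‑5‑methoxyphenoxy)‑3,5‑dimethoxybenzaldehyde; 6 (6‑hydroxyhexyl)triphenylphosphonium bromide (2.5 equiv)
Product: 8 (6Z)‑7‑[4‑[3‑[(1Z)‑7‑hydroxyhept‑1‑en‑1‑yl]‑5‑methoxyphenoxy]‑3,5‑dimethoxyphenyl]hept‑6‑en‑1‑ol, via alkoxide ylide 7 (not isolated)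
Conditions: 6, NaN(SiMe3)2 (2 equiv per 6), THF, −78 to 0 °C; then 3, −78 °C to rt; sat. aq. NH4Cl
Reagents that add atoms: none
Why: Two‑directional Wittig olefination in which the non‑stabilised ylide 7, carried as its sodium alkoxide, should add to both aryl aldehydes under salt‑free kinetic control to give mainly the (Z,Z)‑diene, any E isomer being harmless because step 4 removes both double bonds.

Step 4
Reactants: 8 (6Z)‑7‑[4‑[3‑[(1Z)‑7‑hydroxyhept‑1‑en‑1‑yl]‑5‑methoxyphenoxy]‑3,5‑dimethoxyphenyl]hept‑6‑en‑1‑ol
Product: 9 7‑[4‑[3‑(7‑hydroxyheptyl)‑5‑methoxyphenoxy]‑3,5‑dimethoxyphenyl]heptan‑1‑ol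
Conditions: H2 (1 atm), Pd/C (10 % palladium on carbon), EtOAc, rt
Reagents that add atoms: none
Why: Heterogeneous catalytic hydrogenation should saturate the two 1,2‑disubstituted styrenyl alkenes while the aryl methyl ethers, the diaryl ether and the primary alcohols stay untouched.

Step 5
Reactants: 9 7‑[4‑[3‑(7‑hydroxyheptyl)‑5‑methoxyphenoxy]‑3,5‑dimethoxyphenyl]heptan‑1‑ol
Product: 10 7‑[4‑[3‑methoxy‑5‑(7‑oxoheptyl)phenoxy]‑3,5‑dimethoxyphenyl]heptanal
Conditions: Dess–Martin periodinane (2.5 equiv), CH2Cl2, 0 °C to rt
Reagents that add atoms: none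
Why: Dess–Martin oxidation should convert both primary alcohols into aldehydes without over‑oxidation and without touching the electron‑rich arenes.

Step 6
Reactants: 10 7‑[4‑[3‑methoxy‑5‑(7‑oxoheptyl)phenoxy]‑3,5‑dimethoxyphenyl]heptanal
Product: 12 7,8‑didehydrorobustol tri‑O‑methyl ether (22‑membered cycloalkene; E/Z mixture at C7=C8), via titanium pinacolate 11 (not isolated)
Conditions: TiCl3(DME)1.5, Zn–Cu couple, DME, reflux; 10 added by syringe pump over 36 h (final concentration about 0.003 M), then reflux 6 h
Reagents that add atoms: none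
Why: Low‑valent titanium, generated from TiCl3(DME)1.5 and Zn–Cu couple, transfers one electron to each of the two aliphatic aldehyde groups of 10, and the two titanium‑bound ketyl radicals, carbons of identical and normally electrophilic polarity, recombine to forge the C7–C8 bond as the titanium pinacolate 11, which is deoxygenated on the titanium surface at reflux to the C7=C8 cycloalkene 12 and titanium oxide. The closest known reaction type is the intramolecular McMurry coupling of α,ω‑dialdehydes, which is established for macrocyclic cycloalkenes of twenty and more ring atoms and for cyclophane‑type macrocycles. The single ring closed is the 22‑membered macrocycle (ring C), by head‑to‑head ketyl–ketyl recombination in which both former carbonyl carbons become ring members (a pinacol‑type macrocyclisation; the five‑membered titanium diolate ring of 11 is transient). No stereocentre survives, because the two carbinol centres of 11 are destroyed on deoxygenation and the E/Z geometry of C7=C8 is immaterial once step 7 saturates it. The step needs intramolecular rather than intermolecular coupling, which is secured by slow addition of 10 to excess reagent (pseudo‑high dilution), by the strain‑free, mobile 22‑membered ring hinged at the diaryl ether oxygen, and by the identity of the two 7‑oxoheptyl arms, so that no cross‑selectivity question arises. Chemoselectivity is secured because aryl methyl ethers, the diaryl ether and the saturated chains are inert to low‑valent titanium.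

Step 7
Reactants: 12 7,8‑didehydrorobustol tri‑O‑methyl ether (E/Z mixture)
Product: 13 robustol tri‑O‑methyl ether
Conditions: H2 (1 atm), Pd/C (10 % palladium on carbon), EtOAc, rt
Reagents that add atoms: none
Why: Catalytic hydrogenation of the isolated disubstituted ring alkene should converge both geometric isomers on the saturated tetradecamethylene bridge.

Step 8
Reactants: 13 robustol tri‑O‑methyl ether
Product: 15 robustol, via tris(dibromoboryl) ether 14 (not isolated)
Conditions: BBr3 (6 equiv), CH2Cl2, −78 °C to rt; then ice‑water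
Reagents that add atoms: none
Why: BBr3 O‑demethylation of aryl methyl ethers, in which each methoxy oxygen coordinates boron, bromide attacks the methyl group by SN2 and hydrolysis of the aryloxyboron species 14 should free the three phenols, whereas the diaryl ether, having no sp3 carbon on oxygen, is not cleaved.

**Compound list**

1 | syringaldehyde (4‑hydroxy‑3,5‑dimethoxybenzaldehyde) | COc1cc(C=O)cc(OC)c1O | starting material
2 | 3‑bromo‑5‑methoxybenzaldehyde | COc1cc(Br)cc(C=O)c1 | starting material
3 | 4‑(3‑formyl‑5‑methoxyphenoxy)‑3,5‑dimethoxybenzaldehyde | COc1cc(C=O)cc(OC)c1Oc1cc(OC)cc(C=O)c1 | intermediate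
4 | 6‑bromohexan‑1‑ol | OCCCCCCBr | starting material
5 | triphenylphosphine | c1ccc(cc1)P(c1ccccc1)c1ccccc1 | starting material
6 | (6‑hydroxyhexyl)triphenylphosphonium bromide | [Br-].OCCCCCC[P+](c1ccccc1)(c1ccccc1)c1ccccc1 | intermediate
7 | sodium 6‑(triphenylphosphoranylidene)hexan‑1‑olate (alkoxide ylide) | [Na+].[O-]CCCCCC=P(c1ccccc1)(c1ccccc1)c1ccccc1 | intermediate (not isolated)
8 | (6Z)‑7‑[4‑[3‑[(1Z)‑7‑hydroxyhept‑1‑en‑1‑yl]‑5‑methoxyphenoxy]‑3,5‑dimethoxyphenyl]hept‑6‑en‑1‑ol (Z,Z drawn; E isomers carried along) | COc1cc(/C=C\CCCCCO)cc(OC)c1Oc1cc(OC)cc(/C=C\CCCCCO)c1 | intermediate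
9 | 7‑[4‑[3‑(7‑hydroxyheptyl)‑5‑methoxyphenoxy]‑3,5‑dimethoxyphenyl]heptan‑1‑ol | COc1cc(CCCCCCCO)cc(OC)c1Oc1cc(OC)cc(CCCCCCCO)c1 | intermediate
10 | 7‑[4‑[3‑methoxy‑5‑(7‑oxoheptyl)phenoxy]‑3,5‑dimethoxyphenyl]heptanal | COc1cc(CCCCCCC=O)cc(OC)c1Oc1cc(OC)cc(CCCCCCC=O)c1 | intermediate
11 | titanium 7,8‑diolate (pinacolate) of the robustol tri‑O‑methyl ether macrocycle; both relative configurations at C7/C8, not defined | COc1cc2cc(c1)Oc1c(OC)cc(cc1OC)CCCCCCC3O[Ti]OC3CCCCCC2 | intermediate (not isolated)
12 | 7,8‑didehydrorobustol tri‑O‑methyl ether (22‑membered cycloalkene, C7=C8 in the bridge, E/Z mixture, geometry not specified) | COc1cc2cc(c1)Oc1c(OC)cc(cc1OC)CCCCCCC=CCCCCCC2 | intermediate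
13 | robustol tri‑O‑methyl ether (saturated 22‑membered diaryl ether macrocycle, three OMe) | COc1cc2cc(c1)Oc1c(OC)cc(cc1OC)CCCCCCCCCCCCCC2 | intermediate
14 | robustol tris(dibromoboryl) ether | BrB(Br)Oc1cc2cc(c1)Oc1c(OB(Br)Br)cc(cc1OB(Br)Br)CCCCCCCCCCCCCC2 | intermediate (not isolated)
15 | robustol (achiral) | Oc1cc2cc(c1)Oc1c(O)cc(cc1O)CCCCCCCCCCCCCC2 | target

**Summary**

Total step count: 8. Longest linear sequence: 7 steps (steps 1, 3, 4, 5, 6, 7, 8); step 2 is a one‑step side branch that supplies the phosphonium salt.

Steps most likely to fail, with fallbacks: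

1. Step 6 (McMurry macrocyclisation). Intermolecular reductive coupling may compete and lead to oligomerisation, or the coupling may stop at the pinacol stage or merely reduce the aldehydes. The fallback sets out from dialdehyde 10: double Wittig methylenation (Ph3PCH3Br, KOtBu, THF, 0 °C) should give 1,3‑dimethoxy‑2‑[3‑methoxy‑5‑(oct‑7‑en‑1‑yl)phenoxy]‑5‑(oct‑7‑en‑1‑yl)benzene F1. Ring‑closing metathesis of F1 with second‑generation Grubbs catalyst, RuCl2(H2IMes)(PCy3)(=CHPh), in dilute CH2Cl2 at reflux should then close the same C7=C8 bond with loss of ethene. The fallback comes back to the route at cycloalkene 12.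

2. Step 1 (Ullmann coupling). C–O bond formation may be slow because the phenoxide is doubly ortho‑substituted and deactivated by its para formyl group, so that protodebromination of the aryl bromide takes over. The fallback sets out from 2 and reverses the roles of the partners: Miyaura borylation (B2pin2, PdCl2(dppf), KOAc, dioxane, 80 °C) should give 3‑methoxy‑5‑(4,4,5,5‑tetramethyl‑1,3,2‑dioxaborolan‑2‑yl)benzaldehyde F2. Chan–Lam oxidative coupling of F2 with phenol 1 (Cu(OAc)2, pyridine, B(OH)3, 4 Å molecular sieves, MeCN, air, 70 °C) should then form the ether by reductive elimination from a trivalent copper aryl phenoxide, a mode that tolerates doubly ortho‑substituted phenols. The fallback comes back to the route at 3.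

3. Step 3 (double Wittig). The second olefination may stall because the dianionic alkoxide ylide aggregates and dissolves poorly, leaving mono‑olefinated material. The fallback sets out from 3 and carries the arm terminus at the carboxylate level: Wittig reaction with the ylide from commercial (5‑carboxypentyl)triphenylphosphonium bromide (KOtBu, 2 equiv per salt, THF) should give (6Z)‑7‑[4‑[3‑[(1Z)‑6‑carboxyhex‑1‑en‑1‑yl]‑5‑methoxyphenoxy]‑3,5‑dimethoxyphenyl]hept‑6‑enoic acid F3. Reduction of both carboxylic acids with LiAlH4 (THF, 0 °C to rt), which leaves the styrenyl alkenes alone, should then give the diene diol. The fallback comes back to the route at 8.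

**Further compounds**

F1 | step 6 | 1,3‑dimethoxy‑2‑[3‑methoxy‑5‑(oct‑7‑en‑1‑yl)phenoxy]‑5‑(oct‑7‑en‑1‑yl)benzene | COc1cc(CCCCCCC=C)cc(OC)c1Oc1cc(OC)cc(CCCCCCC=C)c1
F2 | step 1 | 3‑methoxy‑5‑(4,4,5,5‑tetramethyl‑1,3,2‑dioxaborolan‑2‑yl)benzaldehyde | COc1cc(C=O)cc(c1)B1OC(C)(C)C(C)(C)O1
F3 | step 3 | (6Z)‑7‑[4‑[3‑[(1Z)‑6‑carboxyhex‑1‑en‑1‑yl]‑5‑methoxyphenoxy]‑3,5‑dimethoxyphenyl]hept‑6‑enoic acid | COc1cc(/C=C\CCCCC(=O)O)cc(OC)c1Oc1cc(OC)cc(/C=C\CCCCC(=O)O)c1
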